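76.0% of the substrate charged appears in neither reading of the theta run at 20.0 min, where substrate reads 0% and product 24%. The new flask charges coupling partner at 1.20 equiv, so substrate is the limiting reagent and the ledger is kept on it. Each mole of substrate stands in one of three entries: substrate, product, or a hidden entry, which is what remains of the charge when both readings are subtracted.

| flask | substrate | coupling partner | remark | time |
|---|---|---|---|---|
| beta | 0.24 M | 1.7 equiv | run made earlier |  |
| theta | 0.24 M | 2.6 equiv | run made earlier |  |
| flask | 0.24 M | 1.20 equiv |  | 80 min |

| run | time / min | product / % | substrate / % |
|---|---|---|---|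
| beta | 5.00 | 3 | 44 |
| beta | 8.00 | 5 | 29 |
| beta | 12.0 | 15 | 20 |
| beta | 20.0 | 18 | 8 |
| beta | 30.0 | 30 | 5 |
| beta | 40.0 | 45 | 1 |
| beta | 60.0 | 57 | 1 |
| theta | 5.00 | 3 | 26 |
| theta | 8.00 | 5 | 17 |
| theta | 12.0 | 11 | 4 |
| theta | 20.0 | 24 | 0 |
| theta | 30.0 | 36 | 3 |
| theta | 40.0 | 46 | 0 |
| theta | 60.0 | 61 | 0 |

(scatter of a reading: 1.5 percentage points)



- amount of product in percent of the substrate charged, at 15 min, 40 min and 80 min

The substrate entry moves with the partner: at 5.00 min it reads 44% in the beta run and 26% in the theta run. The product entry does not appear to, since at 40.0 min it reads 45% and 46% in the same two runs. The hidden entry therefore seems to empty into product at its own pace. In the theta run, with substrate read at 0% and later 0%, the hidden entry falls from 76.0% at 20.0 min to 39.0% at 60.0 min, and that fall reads as 41.6 min. This is the drain half-life, the time in which the hidden entry loses half its content while substrate no longer feeds it.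

My own reckoning sets an estimated ceiling from it. Had every mole entered the hidden entry at the start, product in the new flask would reach 48.6% at 40 min and 73.7% at 80 min. In the new flask the moles enter over time and not at the start, so the figures should lie below these estimates.

The forecast gives 11%, 36% and 65%, the last of these below the ceiling, holding that “the first step is now slower and partly limiting”.

The new flask gives 11.4%, 36.8% and 65.6%, and the forecast held.

    substrate + coupling partner → intermediate + by-product (k = 0.510 /M/min)
    intermediate → product (k = 0.0170 /min)

In the new flask the half-life of substrate by the first step is 7.9 min at 6.01 min, shorter than the drain half-life of 41.6 min, and intermediate, the hidden entry, is then made 5.74 times faster than it is used up; at 80.0 min that ratio is 0.137. Of the 54.1% of intermediate standing at 40.0 min, the drain half-life with no further feed leaves an estimated 27.8% of the charge at 80.0 min, and the new flask, with 6.4 percentage points of substrate consumed in that time, holds 31.7%.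

All runs were generated by integration from invented constants; noise was put on by code.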